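Late in this run the question is how much starting material can still find reagent, and the charges give a count of that.

    reagent in the reaction phase ⇌ reagent in the second phase, rate k1*([reagent in the reaction phase] - [reagent in the second phase]/K1) per volume of the first phase (K1 = 1.6, k1 = 0.17 h⁻¹)
    starting material + reagent in the reaction phase → target (k2 = 15 M⁻¹ h⁻¹)
    starting material + protic impurity → quenched substrate (k3 = 420 M⁻¹ h⁻¹)
    reagent in the reaction phase + target → over-reaction product (k4 = 1.8 M⁻¹ h⁻¹)

starting material 13 mM; reagent in the second phase 0.700 equiv; protic impurity 1.30 mM; time 5.0 d; volume of the second phase over the first 1.0

1. how much target there is at 5.0 d, in percent of the starting material charged
2. part of the starting material charged that has reacted at 5.0 d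

- in the second phase: reagent in the second phase; everything else is in the first
- charges count per volume of the first phase; a concentration in a rate is the amount of a species over the volume of its own phase; every rate counts per litre of the first phase
- run time (flask): 5.0 d

In the first instants the reagent sits in the second phase and, with none yet in the reaction phase, leaves it with a half-life near 0.272 d. Meanwhile the protic impurity attacks starting material directly. The half-life of starting material by that step, at charged concentrations, is 0.053 d, short against the run of 5.0 d, so this reckoning counts the whole 1.30 mM of impurity as consumed, along with the same amount of starting material.

In the middle, reagent reaching the reaction phase divides between starting material and target. The selectivity factor, the ratio of the two rate constants, is 8.33: at equal concentrations of starting material and target, reagent goes to target that many times faster than to over-reaction product.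

Towards the end the reagent, 9.10 mM against 11.7 mM of starting material after the quench, is the limiting reagent. With the impurity counted so, what stays frozen is a balance of the charges:

surplus of starting material over reagent = (13 mM − 1.30 mM − 9.10 mM) / 13 mM = 20.0%

starting material left = surplus + over-reaction product + reagent unspent in both phases

Each unit of over-reaction product holds a second reagent spent on material already reacted, so that much less reagent reached starting material. This reckoning by hand therefore ends in ceilings: 80.0% reacted and 70.0% of target. It does not say how near the flask comes to them by 5.0 d.

The forecast goes further, to 56.3% of target (53% to 59%) and 71.6% reacted (69% to 74%). It holds the reagent in the reaction phase in quasi-steady state, noting that “Transfer is not fast compared with reaction”.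

The simulation gives 57.3% of target and 72.3% reacted. Target in this flask goes from 51.8% at 2.50 d to 58.8% at 10.0 d. Its balance at 5.00 d is the surplus of 20.0%, plus 4.99% of over-reaction product, plus 2.72% of reagent unspent, which makes 27.7% against 27.7% of starting material found. The same flask with 5.2 mM of protic impurity has a negative surplus, −10.0%. With 7.41% of over-reaction product and 10.8% of reagent unspent, that comes to 8.22%, and this neighbour holds 8.22% of starting material.

The numbers belong to no real substance; the flask was simulated.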